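**Retrosynthetic overview**
- Dryocrassin ABBA is cut at the two outer ArC–CH2 bonds into methylenebis(butanoylphloroglucinol) and two acetylfilicinic acid enone methides, each released from a Mannich base.
- The methylenebis(butanoylphloroglucinol) comes from its di-tert-butyl dicarboxylate, in which a CO2tBu group holds each outer bridge position. The tert-butyl ester is chosen so that this group leaves under acid and not under alkali, and so that the dioxo ester cannot act as an acyl donor.
- That diester is cut into tetraethyl propane-1,1,3,3-tetracarboxylate and two tert-butyl 3,5-dioxooctanoates. The feature used is that the central CH2, the two ring-B carbons bonded to it and the four C–OH carbons next to these form one propane-1,1,3,3-tetracarbonyl unit, while the other three carbons of each ring B (C–CO2R, C–OH, C–butanoyl) are C2–C4 of a 3,5-dioxo ester.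
- Ring order: both rings B are built together, de novo, by a fourfold Claisen cyclocondensation. The two rings A are made from 2,4,6-trihydroxyacetophenone by dearomatising geminal dimethylation and are attached last.

Key step: step 2

Remark: the target has no stereocentre, and its filicinic acid rings are written as one of several rapidly interconverting enol tautomers, as are all compounds of that type below.

**Step 1**
Reactants: 1 tert-butyl acetoacetate (2 equiv); 2 ethyl butanoate (1 equiv)
Product: 4 tert-butyl 3,5-dioxooctanoate, via dilithium dienolate 3 (not isolated)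
Conditions: LiN(iPr)2 (4.1 equiv), THF, −78 → 0 °C; then 2, −78 → 0 °C; cold aq. HCl; chromatography, no distillation
Reagents that add atoms: none
Why: Claisen acylation of the acetoacetate dianion at its terminal carbon by an ester is the standard route to 3,5-dioxo esters, the second equivalent of dianion takes up the acidic proton of the product, and the tert-butyl ester should not lactonise to the 4-hydroxypyranone.

**Step 2**
Reactants: 5 tetraethyl propane-1,1,3,3-tetracarboxylate (1 equiv); 4 tert-butyl 3,5-dioxooctanoate (2.3 equiv)
Product: 8 di-tert-butyl 5,5'-methylenebis(3-butanoyl-2,4,6-trihydroxybenzoate), via acyclic Claisen adduct 6 (not isolated), via single-ring malonate 7 (not isolated)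
Conditions: NaOEt (6 equiv), EtOH, 25 → 78 °C; then toluene, EtOH distilled off, 105 °C; aq. HCl, 0 °C
Reagents that add atoms: none
Why: Proposed new method: ethoxide forms the enolate of 4 at C4 and, in equilibrium, at C2; the C4 carbon acylates one ethyl ester of a malonate unit of 5 (intermolecular Claisen condensation, 6), the C2 carbon then attacks the second ester of the same malonate unit, and tautomerisation of the cyclohexane-1,3,5-trione to the phloroglucinol polyanion takes each ring out of the retro-Claisen equilibria (7, then 8 after a second round on the other malonate unit). The closest known reaction type is the NaOEt-mediated cyclocondensation of diethyl malonate with diethyl 3-oxoglutarate to a phloroglucinoldicarboxylate, here extended to a CH2-linked bis-malonate and to a 3,5-dioxo ester as the three-carbon partner. Each of the two rings B closes in the same mode, a Dieckmann-type 6-(enolendo)-exo-trig C-acylation, and no stereocentre is formed. The step needs chemoselectivity for double C-acylation by 4 over self-condensation and lactonisation of 4 and over O-acylation: the tert-butyl ester of 4 is no acyl donor under these conditions, so the ethyl esters of 5 are the only electrophiles, and O-acyl or pyranone by-products are reopened by ethoxide whereas the aromatic product is not. Regiochemistry follows from connectivity, because C2 and C4 are the only doubly activated carbons of 4 (the butanoyl α-CH2 is several pK units less acidic) and the malonate carbon already carries the central CH2. The selectivity most at risk is ring closure against retro-Michael loss of a malonate from 5 or 7, which is countered by holding the mixture at ethanol reflux, where that cleavage is slow and reversible, until acylation is under way and only then removing ethanol.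

**Step 3**
Reactants: 8 di-tert-butyl 5,5'-methylenebis(3-butanoyl-2,4,6-trihydroxybenzoate)
Product: 10 1,1'-[methylenebis(2,4,6-trihydroxybenzene-3,1-diyl)]di(butan-1-one), via diacid 9 (not isolated)
Conditions: TFA–CH2Cl2 (1:3), 0 °C → rt, N2 sweep; evaporate; then dioxane–H2O (4:1), 90 °C
Reagents that add atoms: none
Why: Acidolysis of the tert-butyl esters (loss of 2-methylpropene while every ring carbon is still substituted) followed by thermal decarboxylation of the 2,4,6-trihydroxybenzoic acids through their β-keto acid tautomers should free one carbon per ring without alkali, so the methylene bridge and the butanoyl groups are not exposed to retro-Friedel–Crafts or deacylation conditions.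

**Step 4**
Reactants: 11 2,4,6-trihydroxyacetophenone
Product: 12 acetylfilicinic acid (2-acetyl-3,5-dihydroxy-6,6-dimethylcyclohexa-2,4-dien-1-one)
Conditions: NaOMe (3 equiv), MeI (2.1 equiv), MeOH, 0 °C → rt; aq. HCl
Reagents that add atoms: iodomethane, CI
Why: Base-mediated C-methylation of the phloroglucinol enolate with dearomatisation (geminal dimethylation) is the established entry to acylfilicinic acids, and limiting iodomethane to about two equivalents should hold the reaction at the dimethyl stage.

**Step 5**
Reactants: 12 acetylfilicinic acid
Product: 13 2-acetyl-4-[(dimethylamino)methyl]-3,5-dihydroxy-6,6-dimethylcyclohexa-2,4-dien-1-one (Mannich base, expected as the zwitterion)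
Conditions: CH2(NMe2)2 (1.05 equiv), MeCN, 0 °C → rt; product collected by filtration
Reagents that add atoms: N,N,N',N'-tetramethylmethanediamine, CN(C)CN(C)C
Why: Mannich aminomethylation, in which the strongly acidic enol of 12 protonates the aminal to the iminium ion and the only unsubstituted nucleophilic ring carbon attacks it.

**Step 6**
Reactants: 10 1,1'-[methylenebis(2,4,6-trihydroxybenzene-3,1-diyl)]di(butan-1-one) (1 equiv); 13 Mannich base of acetylfilicinic acid (2.3 equiv)
Product: 16 dryocrassin ABBA, via enone methide 14 (not isolated), via mono-adduct 15 (not isolated)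
Conditions: dioxane, 70 °C, N2 sweep; dil. aq. HCl work-up
Reagents that add atoms: none
Why: E1cB loss of dimethylamine from the Mannich base gives enone methide 14, which should be captured by the single free, doubly hydroxyl-flanked carbon of each ring B in a conjugate addition (Friedel–Crafts-type alkylation through a quinone methide), with the acidic phenols buffering the amine so that no strong base is present.

**Compound list**
1 | tert-butyl acetoacetate (tert-butyl 3-oxobutanoate) | CC(=O)CC(=O)OC(C)(C)C | starting material
2 | ethyl butanoate (ethyl butyrate) | CCCC(=O)OCC | starting material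
3 | dilithium dienolate of tert-butyl acetoacetate | [Li+].[Li+].C=C([O-])C=C([O-])OC(C)(C)C | intermediate
4 | tert-butyl 3,5-dioxooctanoate | CCCC(=O)CC(=O)CC(=O)OC(C)(C)C | intermediate
5 | tetraethyl propane-1,1,3,3-tetracarboxylate | CCOC(=O)C(CC(C(=O)OCC)C(=O)OCC)C(=O)OCC | starting material
6 | tert-butyl 4-butanoyl-6,8,8-tris(ethoxycarbonyl)-3,5-dioxooctanoate (acyclic Claisen adduct) | CCCC(=O)C(C(=O)CC(=O)OC(C)(C)C)C(=O)C(C(=O)OCC)CC(C(=O)OCC)C(=O)OCC | intermediate
7 | diethyl 2-{[3-butanoyl-5-(tert-butoxycarbonyl)-2,4,6-trihydroxyphenyl]methyl}propanedioate (single-ring malonate) | CCCC(=O)c1c(O)c(C(=O)OC(C)(C)C)c(O)c(CC(C(=O)OCC)C(=O)OCC)c1O | intermediate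
8 | di-tert-butyl 5,5'-methylenebis(3-butanoyl-2,4,6-trihydroxybenzoate) | CCCC(=O)c1c(O)c(C(=O)OC(C)(C)C)c(O)c(Cc2c(O)c(C(=O)OC(C)(C)C)c(O)c(C(=O)CCC)c2O)c1O | intermediate
9 | 5,5'-methylenebis(3-butanoyl-2,4,6-trihydroxybenzoic acid) | CCCC(=O)c1c(O)c(C(=O)O)c(O)c(Cc2c(O)c(C(=O)O)c(O)c(C(=O)CCC)c2O)c1O | intermediate
10 | 1,1'-[methylenebis(2,4,6-trihydroxybenzene-3,1-diyl)]di(butan-1-one) | CCCC(=O)c1c(O)cc(O)c(Cc2c(O)cc(O)c(C(=O)CCC)c2O)c1O | intermediate
11 | 2,4,6-trihydroxyacetophenone | CC(=O)c1c(O)cc(O)cc1O | starting material
12 | acetylfilicinic acid (2-acetyl-3,5-dihydroxy-6,6-dimethylcyclohexa-2,4-dien-1-one) | CC(=O)C1=C(O)C=C(O)C(C)(C)C1=O | intermediate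
13 | 2-acetyl-4-[(dimethylamino)methyl]-3,5-dihydroxy-6,6-dimethylcyclohexa-2,4-dien-1-one | CC(=O)C1=C(O)C(CN(C)C)=C(O)C(C)(C)C1=O | intermediate
14 | 2-acetyl-3-hydroxy-6,6-dimethyl-4-methylidenecyclohex-2-ene-1,5-dione (enone methide) | C=C1C(=O)C(C)(C)C(=O)C(C(C)=O)=C1O | intermediate
15 | mono-adduct: 10 carrying one (acetylfilicinic acid)methyl group on one ring B | CCCC(=O)c1c(O)c(CC2=C(O)C(C)(C)C(=O)C(C(C)=O)=C2O)c(O)c(Cc2c(O)cc(O)c(C(=O)CCC)c2O)c1O | intermediate
16 | dryocrassin ABBA | CCCC(=O)c1c(O)c(CC2=C(O)C(C)(C)C(=O)C(C(C)=O)=C2O)c(O)c(Cc2c(O)c(CC3=C(O)C(C)(C)C(=O)C(C(C)=O)=C3O)c(O)c(C(=O)CCC)c2O)c1O | target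

**Step count**
Total: 6 steps. Longest linear sequence: 4 steps (steps 1, 2, 3 and 6); steps 4 and 5 form the convergent branch.

**Steps most likely to fail**

1. Step 2 (key step). The bis-malonate may cleave at the CH2–malonate bond by retro-Michael reaction at the temperature the Claisen steps need. The sequence may also stall after the first acylation or after the first ring, and the tert-butyl ester may exchange slowly with ethoxide. Fallback with known chemistry, in which ring B is taken from the aromatic pool instead of being built: it sets out from ethyl butanoate 2, which is saponified (aq. NaOH, then HCl) to butanoic acid F1. F1 acylates commercial phloroglucinol under BF3·OEt2 at 90 °C (Friedel–Crafts acylation with the free acid) to give 1-(2,4,6-trihydroxyphenyl)butan-1-one F2. F2, used in threefold excess and recycled, is bridged with aqueous formaldehyde (0.4 equiv) in dilute aqueous NaOH at 0–20 °C (hydroxymethylation, then capture of the quinone methide by a second ring). This comes back to the route at 10 and leaves out steps 1 to 3.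

2. Step 6. The methylene bridges may exchange by retro-Friedel–Crafts fragmentation and recombination, scrambling ring A and ring B units. The enone methide may be captured by acetylfilicinic acid set free through retro-Mannich reaction, or the reaction may stop after one alkylation. Fallback with reversed polarity: it sets out from 10, which is aminomethylated on both free ring carbons with CH2(NMe2)2 (2.2 equiv, MeCN, rt) to give 1,1'-{methylenebis[5-(dimethylaminomethyl)-2,4,6-trihydroxybenzene-3,1-diyl]}di(butan-1-one) F3. F3 is heated with acetylfilicinic acid 12 (2.5 equiv) in dioxane at 70 °C, so that the ortho-quinone methide now forms on ring B and is captured by the free ring carbon of 12. This comes back at 16 and leaves out step 5.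

3. Step 4. Methylation may run on to the tri- and tetramethyl stage, or go to the second free ring carbon or to oxygen, so that site control is poor. Fallback in which the second ring position is blocked: it sets out from 11, which is C-acetylated (Ac2O, BF3·OEt2, Friedel–Crafts) to 1,1'-(2,4,6-trihydroxy-1,3-phenylene)di(ethan-1-one) F4. The single free ring carbon of F4 then takes both methyl groups (MeI, NaOMe, MeOH) to give 2,4-diacetyl-3,5-dihydroxy-6,6-dimethylcyclohexa-2,4-dien-1-one F5. Both acetyl groups are removed in hot 85% H2SO4 (hydrolytic deacylation) to give filicinic acid F6, and one acetyl group is put back with Ac2O and BF3·OEt2. This comes back at 12.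

**Further compounds**
F1 | step 2 | butanoic acid | CCCC(=O)O
F2 | step 2 | 1-(2,4,6-trihydroxyphenyl)butan-1-one | CCCC(=O)c1c(O)cc(O)cc1O
F3 | step 6 | 1,1'-{methylenebis[5-(dimethylaminomethyl)-2,4,6-trihydroxybenzene-3,1-diyl]}di(butan-1-one) | CCCC(=O)c1c(O)c(CN(C)C)c(O)c(Cc2c(O)c(CN(C)C)c(O)c(C(=O)CCC)c2O)c1O
F4 | step 4 | 1,1'-(2,4,6-trihydroxy-1,3-phenylene)di(ethan-1-one) | CC(=O)c1c(O)cc(O)c(C(C)=O)c1O
F5 | step 4 | 2,4-diacetyl-3,5-dihydroxy-6,6-dimethylcyclohexa-2,4-dien-1-one | CC(=O)C1=C(O)C(C(C)=O)=C(O)C(C)(C)C1=O
F6 | step 4 | filicinic acid (3,5-dihydroxy-4,4-dimethylcyclohexa-2,5-dien-1-one) | CC1(C)C(O)=CC(=O)C=C1O
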